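**Retrosynthetic overview**
1. The allyl aryl ether C–O bond is cut last: target 26 ⇒ 7-hydroxy-8-methoxycoumarin 25 + allylic alcohol–lactone 15 (Mitsunobu; 14 + 14 heavy atoms).
2. 15 ⇒ alkynyl lactone 13 by Zr-catalysed methylalumination and formaldehyde trapping, which makes the (E)-alkene.
3. 13 ⇒ aldehyde 7 + chiral allenylboronate 11 (sets C5); 7 ⇒ (S)-lactic acid by dioxolanone allylation (sets C3) and ozonolysis.
4. 25 ⇒ 2-methoxyresorcinol 22 + ethyl propiolate; 22 ⇒ resorcinol by bis-MOM protection, C2 lithiation–borylation–oxidation and O-methylation.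
5. Ring order: temporary dioxolanone (step 1) → γ-lactone (step 5); separately the pyranone ring on the existing benzene ring (step 11); both are complete before the coupling.

Assumption: the (R,R)-tartrate allenylboronate 11 is taken to attack the Si face of aldehyde 7, as (R,R)-tartrate allylboronates do; pivalaldehyde and the tartrate diester are auxiliaries and are treated as reagents.

**Step 1**
Reactants: 1 (S)-lactic acid
Product: 2 (2S,5S)-2-tert-butyl-5-methyl-1,3-dioxolan-4-one
Conditions: t-BuCHO, TsOH·H2O (cat.), H2SO4 (cat.), pentane, reflux (Dean–Stark); crystallisation from pentane/Et2O, −78 °C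
Reagents that add atoms: pivalaldehyde (CC(C)(C)C=O)
Why: Acid-catalysed acetalisation (Seebach self-regeneration of stereocentres) leaves the lactic acid centre untouched and gives the cis acetal, enriched by crystallisation, which stores the chirality at the new C2 centre.

**Step 2**
Reactants: 2 (2S,5S)-2-tert-butyl-5-methyl-1,3-dioxolan-4-one; 3 allyl bromide
Product: 5 (2S,5R)-2-tert-butyl-5-methyl-5-(prop-2-en-1-yl)-1,3-dioxolan-4-one, via lithium enolate 4 (not isolated)
Conditions: LiN(i-Pr)2, THF, −78 °C; allyl bromide, −78 → −30 °C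
Reagents that add atoms: lithium diisopropylamide ([Li]N(C(C)C)C(C)C)
Why: Enolate alkylation in which allyl bromide attacks the planar lithium enolate anti to the tert-butyl group, so allyl replaces the former hydrogen and the quaternary centre (the future C3, R) is set with high selectivity.

**Step 3**
Reactants: 5 (2S,5R)-2-tert-butyl-5-methyl-5-(prop-2-en-1-yl)-1,3-dioxolan-4-one
Product: 7 2-[(2S,4R)-2-tert-butyl-4-methyl-5-oxo-1,3-dioxolan-4-yl]acetaldehyde, via ozonide 6 (not isolated)
Conditions: O3, CH2Cl2, −78 °C; PPh3, −78 °C → rt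
Reagents that add atoms: ozone ([O-][O+]=O)
Why: Ozonolysis with reductive work-up cleaves only the terminal alkene; the acetal ester and the quaternary centre are inert.

**Step 4**
Reactants: 8 propargyl bromide
Product: 11 bis(2,4-dimethylpentan-3-yl) (4R,5R)-2-(propa-1,2-dien-1-yl)-1,3,2-dioxaborolane-4,5-dicarboxylate, via allenylmagnesium bromide 9 (not isolated), via allenylboronic acid 10 (not isolated)
Conditions: Mg, HgCl2 (cat.), Et2O, 0 °C; B(OMe)3, −78 °C; aq. HCl; then bis(2,4-dimethylpentan-3-yl) L-tartrate, 4 Å molecular sieves, toluene, rt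
Reagents that add atoms: magnesium ([Mg]); trimethyl borate (COB(OC)OC); bis(2,4-dimethylpentan-3-yl) L-tartrate (CC(C)C(C(C)C)OC(=O)[C@H](O)[C@@H](O)C(=O)OC(C(C)C)C(C)C)
Why: Magnesium insertion with propargyl–allenyl transposition, borylation and esterification with the C2-symmetric tartrate diester give the chiral allenylboronate (Yamamoto reagent), whose two centres come unchanged from L-tartaric acid.

**Step 5**
Reactants: 7 2-[(2S,4R)-2-tert-butyl-4-methyl-5-oxo-1,3-dioxolan-4-yl]acetaldehyde; 11 bis(2,4-dimethylpentan-3-yl) (4R,5R)-2-(propa-1,2-dien-1-yl)-1,3,2-dioxaborolane-4,5-dicarboxylate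
Product: 13 (3R,5S)-3-hydroxy-3-methyl-5-(prop-2-yn-1-yl)oxolan-2-one, via hydroxy dioxolanone 12 (not isolated)
Conditions: toluene, 4 Å molecular sieves, −78 °C; H2O work-up; TsOH·H2O (cat.), CH2Cl2, rt
Reagents that add atoms: none
Why: Allenylboration through a closed six-membered SE2′ transition state delivers the propargyl group to the Si face under tartrate control (new carbinol centre S), and acid-catalysed acyl transfer from the activated dioxolanone to this hydroxyl closes the γ-lactone with loss of pivalaldehyde and retention at both centres.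

**Step 6**
Reactants: 13 (3R,5S)-3-hydroxy-3-methyl-5-(prop-2-yn-1-yl)oxolan-2-one
Product: 15 (3R,5S)-3-hydroxy-5-[(2E)-4-hydroxy-2-methylbut-2-en-1-yl]-3-methyloxolan-2-one, via alkenylalane 14 (not isolated)
Conditions: Me3Al (4 equiv), Cp2ZrCl2 (0.2 equiv), H2O (1.5 equiv), CH2Cl2, −23 °C; (CH2O)n, −23 °C → rt; aq. potassium sodium tartrate
Reagents that add atoms: trimethylaluminium (C[Al](C)C); formaldehyde as paraformaldehyde (C=O)
Why: Zirconium-catalysed syn-methylalumination of the terminal alkyne (Negishi carboalumination, water-accelerated) puts methyl on the internal carbon, and addition of the alkenylalane to formaldehyde with retention gives the (E)-allylic alcohol, while the tertiary hydroxyl is masked as its aluminium alkoxide and the lactone should be inert to Me3Al at −23 °C.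

**Step 7**
Reactants: 16 resorcinol
Product: 17 1,3-bis(methoxymethoxy)benzene
Conditions: NaH, MOMCl, DMF, 0 °C → rt
Reagents that add atoms: chloromethyl methyl ether (COCCl)
Why: Double Williamson O-alkylation protects both phenols and installs two cooperating ortho-directing groups.

**Step 8**
Reactants: 17 1,3-bis(methoxymethoxy)benzene
Product: 20 2,6-bis(methoxymethoxy)phenol, via aryllithium 18 (not isolated), via lithium arylborate 19 (not isolated)
Conditions: n-BuLi, THF, 0 °C → rt; B(OMe)3, −78 °C → rt; 30% aq. H2O2, 0 °C → rt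
Reagents that add atoms: n-butyllithium (CCCC[Li]); trimethyl borate (COB(OC)OC); hydrogen peroxide (OO)
Why: Directed ortho-metalation at C2 between the two MOM ethers, borylation and oxidative boron-to-oxygen migration give the phenol at a single position.

**Step 9**
Reactants: 20 2,6-bis(methoxymethoxy)phenol
Product: 21 2-methoxy-1,3-bis(methoxymethoxy)benzene
Conditions: MeI, K2CO3, acetone, reflux
Reagents that add atoms: iodomethane (CI)
Why: Williamson O-methylation of the only free phenol.

**Step 10**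
Reactants: 21 2-methoxy-1,3-bis(methoxymethoxy)benzene
Product: 22 2-methoxybenzene-1,3-diol
Conditions: HCl (cat.), MeOH, 50 °C
Reagents that add atoms: none
Why: Acid-catalysed acetal exchange removes both MOM groups as dimethoxymethane while the aryl methyl ether is stable.

**Step 11**
Reactants: 22 2-methoxybenzene-1,3-diol; 23 ethyl propiolate
Product: 25 7-hydroxy-8-methoxy-2H-chromen-2-one, via cis-cinnamate 24 (not isolated)
Conditions: ZnCl2 (1 equiv), 1,4-dioxane, 95 °C
Reagents that add atoms: none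
Why: Lewis acid-promoted hydroarylation of the propiolate at C4 of the resorcinol (ortho to one hydroxyl, para to the other; C4 and C6 are equivalent) followed by lactonisation (Pechmann-type coumarin synthesis) forms the pyranone ring.

**Step 12**
Reactants: 15 (3R,5S)-3-hydroxy-5-[(2E)-4-hydroxy-2-methylbut-2-en-1-yl]-3-methyloxolan-2-one; 25 7-hydroxy-8-methoxy-2H-chromen-2-one
Product: 26 (3R,5S)-3-hydroxy-5-{(2E)-4-[(8-methoxy-2-oxo-2H-chromen-7-yl)oxy]-2-methylbut-2-en-1-yl}-3-methyloxolan-2-one
Conditions: PPh3, DIAD, THF, 0 °C → rt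
Reagents that add atoms: none
Why: Mitsunobu etherification in which the acidic 7-hydroxyl displaces the activated primary allylic alcohol in an SN2 sense; the tertiary alcohol cannot be activated, and the (E)-alkene and both stereocentres are untouched.

**Compound list**
1 | (S)-lactic acid | C[C@H](O)C(=O)O | starting material
2 | (2S,5S)-2-tert-butyl-5-methyl-1,3-dioxolan-4-one | C[C@@H]1O[C@@H](OC1=O)C(C)(C)C | intermediate
3 | allyl bromide | C=CCBr | starting material
4 | lithium (2S)-2-tert-butyl-5-methyl-1,3-dioxol-4-olate (lithium enolate of 2) | [Li]OC1=C(C)O[C@@H](O1)C(C)(C)C | intermediate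
5 | (2S,5R)-2-tert-butyl-5-methyl-5-(prop-2-en-1-yl)-1,3-dioxolan-4-one | C=CC[C@@]1(C)O[C@@H](OC1=O)C(C)(C)C | intermediate
6 | (2S,5R)-2-tert-butyl-5-methyl-5-[(1,2,4-trioxolan-3-yl)methyl]-1,3-dioxolan-4-one (ozonide, mixture at the trioxolane carbon) | C1OOC(O1)C[C@@]2(C)O[C@@H](OC2=O)C(C)(C)C | intermediate
7 | 2-[(2S,4R)-2-tert-butyl-4-methyl-5-oxo-1,3-dioxolan-4-yl]acetaldehyde | O=CC[C@@]1(C)O[C@@H](OC1=O)C(C)(C)C | intermediate
8 | propargyl bromide | C#CCBr | starting material
9 | allenylmagnesium bromide | C=C=C[Mg]Br | intermediate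
10 | allenylboronic acid | C=C=CB(O)O | intermediate
11 | bis(2,4-dimethylpentan-3-yl) (4R,5R)-2-(propa-1,2-dien-1-yl)-1,3,2-dioxaborolane-4,5-dicarboxylate | CC(C)C(C(C)C)OC(=O)[C@H](O1)[C@@H](OB1C=C=C)C(=O)OC(C(C)C)C(C)C | intermediate
12 | (2S,5R)-2-tert-butyl-5-[(2S)-2-hydroxypent-4-yn-1-yl]-5-methyl-1,3-dioxolan-4-one | C#CC[C@H](O)C[C@@]1(C)O[C@@H](OC1=O)C(C)(C)C | intermediate
13 | (3R,5S)-3-hydroxy-3-methyl-5-(prop-2-yn-1-yl)oxolan-2-one | C#CC[C@H]1C[C@@](C)(O)C(=O)O1 | intermediate
14 | dimethylaluminium alkoxide of (3R,5S)-5-[(2E)-3-(dimethylalumanyl)-2-methylprop-2-en-1-yl]-3-hydroxy-3-methyloxolan-2-one | C[Al](C)/C=C(\C)C[C@H]1C[C@@](C)(O[Al](C)C)C(=O)O1 | intermediate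
15 | (3R,5S)-3-hydroxy-5-[(2E)-4-hydroxy-2-methylbut-2-en-1-yl]-3-methyloxolan-2-one | OC/C=C(\C)C[C@H]1C[C@@](C)(O)C(=O)O1 | intermediate
16 | resorcinol | Oc1cccc(O)c1 | starting material
17 | 1,3-bis(methoxymethoxy)benzene | COCOc1cccc(OCOC)c1 | intermediate
18 | 2,6-bis(methoxymethoxy)phenyllithium | [Li]c1c(OCOC)cccc1OCOC | intermediate
19 | lithium [2,6-bis(methoxymethoxy)phenyl]trimethoxyborate | [Li+].CO[B-](OC)(OC)c1c(OCOC)cccc1OCOC | intermediate
20 | 2,6-bis(methoxymethoxy)phenol | COCOc1cccc(OCOC)c1O | intermediate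
21 | 2-methoxy-1,3-bis(methoxymethoxy)benzene | COCOc1cccc(OCOC)c1OC | intermediate
22 | 2-methoxybenzene-1,3-diol | COc1c(O)cccc1O | intermediate
23 | ethyl propiolate | CCOC(=O)C#C | starting material
24 | ethyl (2Z)-3-(2,4-dihydroxy-3-methoxyphenyl)prop-2-enoate | CCOC(=O)/C=C\c1ccc(O)c(OC)c1O | intermediate
25 | 7-hydroxy-8-methoxy-2H-chromen-2-one | COc1c(O)ccc2ccc(=O)oc12 | intermediate
26 | (3R,5S)-3-hydroxy-5-{(2E)-4-[(8-methoxy-2-oxo-2H-chromen-7-yl)oxy]-2-methylbut-2-en-1-yl}-3-methyloxolan-2-one | COc1c(OC/C=C(\C)C[C@H]2C[C@@](C)(O)C(=O)O2)ccc2ccc(=O)oc12 | target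

**Step count**
Total steps: 12. Longest linear sequence: 6 steps (steps 1 → 2 → 3 → 5 → 6 → 12, or equally steps 7 → 8 → 9 → 10 → 11 → 12).

**Three steps most likely to fail**

Step 6. The neutral alkenylalane may add sluggishly to paraformaldehyde, and the lactone rules out activation as an ate complex with n-BuLi. The fallback sets out from 13: the same methylalumination is quenched with I2 (THF, −30 °C) and the product is isolated as the vinyl iodide (3R,5S)-3-hydroxy-5-[(2E)-3-iodo-2-methylprop-2-en-1-yl]-3-methyloxolan-2-one F1. The last carbon is then introduced by a Stille coupling with Bu3SnCH2OH and Pd(PPh3)4 (1,4-dioxane, 90 °C), which keeps the alkene geometry and returns to the route at 15.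

Step 5. The allenylboronic acid is sensitive, and facial control on this β-quaternary aldehyde may be modest. The fallback sets out from 5, sets C5 by resolving a terminal epoxide and forms the C6–C7 bond with an acetylide. Epoxidation with mCPBA (CH2Cl2, NaHCO3) gives the epoxide pair (2S,5R)-2-tert-butyl-5-methyl-5-{[(2R)-oxiran-2-yl]methyl}-1,3-dioxolan-4-one F2 and (2S,5R)-2-tert-butyl-5-methyl-5-{[(2S)-oxiran-2-yl]methyl}-1,3-dioxolan-4-one F3. Hydrolytic kinetic resolution with (R,R)-(salen)Co(OAc) (salen = N,N′-bis(3,5-di-tert-butylsalicylidene)cyclohexane-1,2-diaminate; 0.5 mol %, H2O 0.55 equiv) uses the catalyst enantiomer that hydrolyses F3; it gives the diol (2S,5R)-2-tert-butyl-5-[(2S)-2,3-dihydroxypropyl]-5-methyl-1,3-dioxolan-4-one F4 and leaves F2, which is separated. F2 is opened at its CH2 terminus by LiC≡CSiMe3 and BF3·OEt2 (THF, −78 °C) to (2S,5R)-2-tert-butyl-5-[(2S)-2-hydroxy-5-(trimethylsilyl)pent-4-yn-1-yl]-5-methyl-1,3-dioxolan-4-one F5. TsOH (cat.) lactonises F5 to (3R,5S)-3-hydroxy-3-methyl-5-[3-(trimethylsilyl)prop-2-yn-1-yl]oxolan-2-one F6, and Bu4NF/AcOH removes the silyl group, returning to the route at 13.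

Step 11. The ZnCl2-promoted propiolate condensation can give low yields with a free, oxidation-prone trioxygenated arene. The fallback sets out from 22: Vilsmeier–Haack formylation (POCl3, DMF, MeCN, 0 °C → rt; aq. NaOAc) gives 2,4-dihydroxy-3-methoxybenzaldehyde F7. Wittig olefination with Ph3P=CHCO2Et in N,N-diethylaniline at reflux gives ethyl (2E)-3-(2,4-dihydroxy-3-methoxyphenyl)prop-2-enoate F8, which isomerises thermally to 24 and lactonises, returning to the route at 25.

**Further compounds**
F1 | step 6 | (3R,5S)-3-hydroxy-5-[(2E)-3-iodo-2-methylprop-2-en-1-yl]-3-methyloxolan-2-one | I/C=C(\C)C[C@H]1C[C@@](C)(O)C(=O)O1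
F2 | step 5 | (2S,5R)-2-tert-butyl-5-methyl-5-{[(2R)-oxiran-2-yl]methyl}-1,3-dioxolan-4-one | C1O[C@@H]1C[C@@]2(C)O[C@@H](OC2=O)C(C)(C)C
F3 | step 5 | (2S,5R)-2-tert-butyl-5-methyl-5-{[(2S)-oxiran-2-yl]methyl}-1,3-dioxolan-4-one | C1O[C@H]1C[C@@]2(C)O[C@@H](OC2=O)C(C)(C)C
F4 | step 5 | (2S,5R)-2-tert-butyl-5-[(2S)-2,3-dihydroxypropyl]-5-methyl-1,3-dioxolan-4-one | OC[C@@H](O)C[C@@]1(C)O[C@@H](OC1=O)C(C)(C)C
F5 | step 5 | (2S,5R)-2-tert-butyl-5-[(2S)-2-hydroxy-5-(trimethylsilyl)pent-4-yn-1-yl]-5-methyl-1,3-dioxolan-4-one | C[Si](C)(C)C#CC[C@H](O)C[C@@]1(C)O[C@@H](OC1=O)C(C)(C)C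
F6 | step 5 | (3R,5S)-3-hydroxy-3-methyl-5-[3-(trimethylsilyl)prop-2-yn-1-yl]oxolan-2-one | C[Si](C)(C)C#CC[C@H]1C[C@@](C)(O)C(=O)O1
F7 | step 11 | 2,4-dihydroxy-3-methoxybenzaldehyde | COc1c(O)ccc(C=O)c1O
F8 | step 11 | ethyl (2E)-3-(2,4-dihydroxy-3-methoxyphenyl)prop-2-enoate | CCOC(=O)/C=C/c1ccc(O)c(OC)c1O
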